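The cyclohexenone ring is made last, from a four-membered ring. Cyclobutanone 16 already holds the ketone carbon C1, the quaternary carbon C6, the methoxy carbon C4 and every stereocentre. A nickel-catalysed formal [4+2] ring expansion inserts acetylene into its C(=O)–CH(OMe) bond, forming C1–C2 and C3–C4 in one operation and creating the C2=C3 alkene. The step exploits the O=C1–C2=C3–C4(OMe) array of the cyclohexenone ring, whose two carbons between ketone and methoxy carbon map onto an alkyne. Cyclobutanone 16 comes from an Evans syn-aldol adduct through an allyl ketone, a sulfonium ylide spiroannulation and α-methoxylation.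

Key step: step 9

Remark on the chemistry: locants C1–C6 are those of the cyclohex-2-en-1-one ring of the target, and the Lewis-acid-induced oxaspiropentane-to-cyclobutanone shift is assumed to occur with inversion at the carbon that receives the migrating CH2 group.

Step 1
Reactants: 1 (R)-4-benzyl-3-propanoyl-1,3-oxazolidin-2-one; 2 3,4,5-trimethoxybenzaldehyde
Product: 4 (4R)-4-benzyl-3-[(2R,3R)-3-hydroxy-2-methyl-3-(3,4,5-trimethoxyphenyl)propanoyl]-1,3-oxazolidin-2-one, via Z-boron enolate 3 (not isolated)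
Conditions: Bu2BOTf, i-Pr2NEt, CH2Cl2, 0 °C; then 2, −78 to 0 °C; then MeOH, pH 7 buffer, H2O2
Reagents that add atoms: none
Why: Evans syn-aldol reaction; the Z-boron enolate reacts through a closed chair transition state on the enolate face away from the benzyl group, which should set both the carbinol and the methyl-bearing centre as (2R,3R).

Step 2
Reactants: 4 aldol adduct
Product: 5 (2R,3R)-3-hydroxy-N-methoxy-N,2-dimethyl-3-(3,4,5-trimethoxyphenyl)propanamide
Conditions: MeNH(OMe)·HCl, AlMe3, CH2Cl2, −10 to 0 °C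
Reagents that add atoms: N,O-dimethylhydroxylamine hydrochloride, CNOC.Cl
Why: Transamidation of the imide by the aluminium amide, assisted by the free β-hydroxyl, should release the auxiliary without touching either stereocentre.

Step 3
Reactants: 5 hydroxy amide
Product: 6 (2R,3R)-3-[(tert-butyldimethylsilyl)oxy]-N-methoxy-N,2-dimethyl-3-(3,4,5-trimethoxyphenyl)propanamide
Conditions: TBSOTf, 2,6-lutidine, CH2Cl2, 0 °C
Reagents that add atoms: tert-butyldimethylsilyl triflate, CC(C)(C)[Si](C)(C)OS(=O)(=O)C(F)(F)F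
Why: Silylation of the secondary benzylic alcohol blocks retro-aldol cleavage and hemiketal formation with the later cyclobutanone.

Step 4
Reactants: 6 silyl ether amide; 7 allylmagnesium bromide
Product: 8 (1R,2R)-1-[(tert-butyldimethylsilyl)oxy]-2-methyl-1-(3,4,5-trimethoxyphenyl)hex-5-en-3-one
Conditions: CH2=CHCH2MgBr, THF, −78 to −20 °C; cold aq. NH4Cl
Reagents that add atoms: none
Why: Grignard acylation of an N-methoxy-N-methylamide stops at the ketone, and the cold neutral quench should keep the β,γ-unsaturated ketone from conjugating or epimerising.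

Step 5
Reactants: 8 allyl ketone; 9 cyclopropyldiphenylsulfonium tetrafluoroborate
Product: 11 (2S)-2-allyl-2-[(1R,2S)-1-[(tert-butyldimethylsilyl)oxy]-1-(3,4,5-trimethoxyphenyl)propan-2-yl]cyclobutan-1-one, via oxaspiropentane 10 (not isolated)
Conditions: 9, KN(SiMe3)2, DME, −78 to −45 °C; then 8, −45 to 0 °C; then LiBF4 (cat.), 25 °C
Reagents that add atoms: none
Why: Sulfonium ylide spiroannulation; the cyclopropylide should add to the ketone anti to the large CH(OTBS)Ar group of the adjacent centre and past its hydrogen, and the Lewis-acid-induced 1,2-shift of a cyclopropane CH2 with inversion at the tertiary carbon then sets the quaternary centre.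

Step 6
Reactants: 11 cyclobutanone
Product: 13 (2S,4R)-4-allyl-2-hydroxy-4-[(1R,2S)-1-[(tert-butyldimethylsilyl)oxy]-1-(3,4,5-trimethoxyphenyl)propan-2-yl]cyclobutan-1-one, via potassium enolate 12 (not isolated)
Conditions: KN(SiMe3)2, THF, −78 °C; then 2-(phenylsulfonyl)-3-phenyloxaziridine, −78 °C; aq. NH4Cl
Reagents that add atoms: 2-(phenylsulfonyl)-3-phenyloxaziridine, O=S(=O)(N1OC1c1ccccc1)c1ccccc1
Why: Only the CH2 side can enolise, and electrophilic hydroxylation of the enolate should occur on the face of the smaller allyl group; this configuration is provisional and is reset in step 8.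

Step 7
Reactants: 13 hydroxy ketone
Product: 14 (2S,4R)-4-allyl-4-[(1R,2S)-1-[(tert-butyldimethylsilyl)oxy]-1-(3,4,5-trimethoxyphenyl)propan-2-yl]-2-methoxycyclobutan-1-one
Conditions: MeOTf, 2,6-di-tert-butyl-4-methylpyridine, CH2Cl2, 0 to 25 °C
Reagents that add atoms: methyl triflate, COS(=O)(=O)C(F)(F)F
Why: O-methylation under non-basic conditions should avoid α-ketol rearrangement and C-alkylation of the strained hydroxy ketone.

Step 8
Reactants: 14 methoxy ketone
Product: 16 (2R,4R)-4-allyl-4-[(1R,2S)-1-[(tert-butyldimethylsilyl)oxy]-1-(3,4,5-trimethoxyphenyl)propan-2-yl]-2-methoxycyclobutan-1-one, via lithium enolate 15 (not isolated)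
Conditions: LiN(SiMe3)2, THF, −78 °C; then AcOH, −78 °C
Reagents that add atoms: none
Why: Kinetic protonation of the planar enolate on the face of the smaller allyl group should place the methoxy group cis to the bulky side chain, which is also the thermodynamically preferred 1,3-cis pseudo-diequatorial arrangement.

Step 9
Reactants: 16 methoxycyclobutanone; 17 acetylene
Product: 20 (4R,6R)-6-allyl-6-[(1R,2S)-1-[(tert-butyldimethylsilyl)oxy]-1-(3,4,5-trimethoxyphenyl)propan-2-yl]-4-methoxycyclohex-2-en-1-one, via oxanickelacyclopentene 18 (not isolated), via nickelacycloheptenone 19 (not isolated)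
Conditions: Ni(cod)2 (10 mol %), PCy3 (20 mol %), 17 (slow feed as a toluene solution, about 3 equiv), toluene, 60 °C
Reagents that add atoms: none
Why: Proposed new method: zerovalent nickel should bind the strained ketone and acetylene and couple them by oxidative cyclisation to the spiro oxanickelacyclopentene 18 (five-membered metallacycle, forming C1–C2); β-carbon elimination then opens the four-membered ring to the seven-membered nickelacycle 19, and C(sp3)–C(sp2) reductive elimination closes the cyclohexenone (forming C3–C4) and returns the catalyst. The closest known reaction type is the nickel-catalysed insertion of internal alkynes into the C(=O)–C bond of cyclobutanones, 3-oxetanones and 3-azetidinones; the last two show that a heteroatom-bearing carbon can migrate to nickel, but neither acetylene itself nor an α-alkoxy α'-quaternary cyclobutanone has been used. The six-membered ring is closed by reductive ring contraction of a nickelacycle, not by a chain cyclisation, so the cis geometry of C2=C3 follows from syn addition across the alkyne. No stereocentre is created: C6 is a spectator and C4 should be carried over with retention, because β-carbon elimination and reductive elimination both retain configuration at the migrating carbon. The step needs cleavage of the C(=O)–CH(OMe) bond and not the C(=O)–C6 bond, which the quaternary carbon secures because its migration would give a tertiary alkylnickel while the methoxy-bearing secondary carbon is unhindered and can chelate the metal; it also needs cross-annulation to outrun acetylene oligomerisation, which slow feeding of the smallest possible alkyne to the strained ketone is meant to secure.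

Step 10
Reactants: 20 silyl-protected megaphone
Product: 21 megaphone, (4R,6R)-6-allyl-6-[(1R,2S)-1-hydroxy-1-(3,4,5-trimethoxyphenyl)propan-2-yl]-4-methoxycyclohex-2-en-1-one
Conditions: HF·pyridine, pyridine, THF, 0 to 25 °C
Reagents that add atoms: none
Why: Buffered fluoride cleavage of the Si–O bond should leave the enone, the allyl group and the methyl ethers untouched.

Step 11
Reactants: 21 megaphone
Product: 22 megaphone acetate, (1R,2S)-2-[(1R,5R)-1-allyl-5-methoxy-2-oxocyclohex-3-en-1-yl]-1-(3,4,5-trimethoxyphenyl)propyl acetate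
Conditions: Ac2O, pyridine, DMAP (cat.), CH2Cl2, 25 °C
Reagents that add atoms: acetic anhydride, CC(=O)OC(C)=O
Why: DMAP-catalysed acylation of the secondary benzylic alcohol should proceed without affecting any stereocentre.

Compound list
1 | (R)-4-benzyl-3-propanoyl-1,3-oxazolidin-2-one | CCC(=O)N1[C@H](Cc2ccccc2)COC1=O | starting material
2 | 3,4,5-trimethoxybenzaldehyde | COc1cc(C=O)cc(OC)c1OC | starting material
3 | (Z)-dibutylboron enolate of 1 | C/C=C(\OB(CCCC)CCCC)N1[C@H](Cc2ccccc2)COC1=O | intermediate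
4 | (4R)-4-benzyl-3-[(2R,3R)-3-hydroxy-2-methyl-3-(3,4,5-trimethoxyphenyl)propanoyl]-1,3-oxazolidin-2-one | O=C([C@H](C)[C@@H](O)c1cc(OC)c(OC)c(OC)c1)N1[C@H](Cc2ccccc2)COC1=O | intermediate
5 | (2R,3R)-3-hydroxy-N-methoxy-N,2-dimethyl-3-(3,4,5-trimethoxyphenyl)propanamide | CON(C)C(=O)[C@H](C)[C@@H](O)c1cc(OC)c(OC)c(OC)c1 | intermediate
6 | (2R,3R)-3-[(tert-butyldimethylsilyl)oxy]-N-methoxy-N,2-dimethyl-3-(3,4,5-trimethoxyphenyl)propanamide | CON(C)C(=O)[C@H](C)[C@@H](O[Si](C)(C)C(C)(C)C)c1cc(OC)c(OC)c(OC)c1 | intermediate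
7 | allylmagnesium bromide | C=CC[Mg]Br | starting material
8 | (1R,2R)-1-[(tert-butyldimethylsilyl)oxy]-2-methyl-1-(3,4,5-trimethoxyphenyl)hex-5-en-3-one | C=CCC(=O)[C@H](C)[C@@H](O[Si](C)(C)C(C)(C)C)c1cc(OC)c(OC)c(OC)c1 | intermediate
9 | cyclopropyldiphenylsulfonium tetrafluoroborate | C1CC1[S+](c1ccccc1)c1ccccc1.F[B-](F)(F)F | starting material
10 | (2S)-2-allyl-2-[(1R,2R)-1-[(tert-butyldimethylsilyl)oxy]-1-(3,4,5-trimethoxyphenyl)propan-2-yl]-1-oxaspiro[2.2]pentane | C=CC[C@@]1([C@H](C)[C@@H](O[Si](C)(C)C(C)(C)C)c2cc(OC)c(OC)c(OC)c2)OC13CC3 | intermediate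
11 | (2S)-2-allyl-2-[(1R,2S)-1-[(tert-butyldimethylsilyl)oxy]-1-(3,4,5-trimethoxyphenyl)propan-2-yl]cyclobutan-1-one | C=CC[C@]1([C@H](C)[C@@H](O[Si](C)(C)C(C)(C)C)c2cc(OC)c(OC)c(OC)c2)CCC1=O | intermediate
12 | potassium enolate of 11 (enolate double bond towards the ring CH2) | C=CC[C@]1([C@H](C)[C@@H](O[Si](C)(C)C(C)(C)C)c2cc(OC)c(OC)c(OC)c2)CC=C1[O-].[K+] | intermediate
13 | (2S,4R)-4-allyl-2-hydroxy-4-[(1R,2S)-1-[(tert-butyldimethylsilyl)oxy]-1-(3,4,5-trimethoxyphenyl)propan-2-yl]cyclobutan-1-one (OH cis to allyl) | C=CC[C@]1([C@H](C)[C@@H](O[Si](C)(C)C(C)(C)C)c2cc(OC)c(OC)c(OC)c2)C[C@H](O)C1=O | intermediate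
14 | (2S,4R)-4-allyl-4-[(1R,2S)-1-[(tert-butyldimethylsilyl)oxy]-1-(3,4,5-trimethoxyphenyl)propan-2-yl]-2-methoxycyclobutan-1-one (OMe cis to allyl) | C=CC[C@]1([C@H](C)[C@@H](O[Si](C)(C)C(C)(C)C)c2cc(OC)c(OC)c(OC)c2)C[C@H](OC)C1=O | intermediate
15 | lithium enolate of 14 (methoxy-substituted enolate carbon) | C=CC[C@]1([C@H](C)[C@@H](O[Si](C)(C)C(C)(C)C)c2cc(OC)c(OC)c(OC)c2)CC(OC)=C1[O-].[Li+] | intermediate
16 | (2R,4R)-4-allyl-4-[(1R,2S)-1-[(tert-butyldimethylsilyl)oxy]-1-(3,4,5-trimethoxyphenyl)propan-2-yl]-2-methoxycyclobutan-1-one (OMe cis to the side chain) | C=CC[C@]1([C@H](C)[C@@H](O[Si](C)(C)C(C)(C)C)c2cc(OC)c(OC)c(OC)c2)C[C@@H](OC)C1=O | intermediate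
17 | acetylene | C#C | starting material
18 | spiro oxanickelacyclopentene of divalent nickel, Ni(PCy3): ring O–Ni–CH=CH–C spiro-fused at the former carbonyl carbon of 16, other centres as in 16 | C=CC[C@]1([C@H](C)[C@@H](O[Si](C)(C)C(C)(C)C)c2cc(OC)c(OC)c(OC)c2)C[C@@H](OC)C13O[Ni]C=C3.C1CCC(CC1)P(C1CCCCC1)C1CCCCC1 | intermediate
19 | seven-membered nickelacycloheptenone of divalent nickel, Ni(PCy3): Ni bound to the methoxy carbon and to the vinyl carbon of the new enone, other centres as in 16 | C=CC[C@]1([C@H](C)[C@@H](O[Si](C)(C)C(C)(C)C)c2cc(OC)c(OC)c(OC)c2)C[C@@H](OC)[Ni]C=CC1=O.C1CCC(CC1)P(C1CCCCC1)C1CCCCC1 | intermediate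
20 | (4R,6R)-6-allyl-6-[(1R,2S)-1-[(tert-butyldimethylsilyl)oxy]-1-(3,4,5-trimethoxyphenyl)propan-2-yl]-4-methoxycyclohex-2-en-1-one | C=CC[C@]1([C@H](C)[C@@H](O[Si](C)(C)C(C)(C)C)c2cc(OC)c(OC)c(OC)c2)C[C@@H](OC)C=CC1=O | intermediate
21 | megaphone, (4R,6R)-6-allyl-6-[(1R,2S)-1-hydroxy-1-(3,4,5-trimethoxyphenyl)propan-2-yl]-4-methoxycyclohex-2-en-1-one | C=CC[C@]1([C@H](C)[C@@H](O)c2cc(OC)c(OC)c(OC)c2)C[C@@H](OC)C=CC1=O | intermediate
22 | megaphone acetate, (1R,2S)-2-[(1R,5R)-1-allyl-5-methoxy-2-oxocyclohex-3-en-1-yl]-1-(3,4,5-trimethoxyphenyl)propyl acetate | C=CC[C@]1([C@H](C)[C@@H](OC(C)=O)c2cc(OC)c(OC)c(OC)c2)C[C@@H](OC)C=CC1=O | target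

Total step count: 11. Longest linear sequence: 11 steps (fully linear from 1).

Steps most likely to fail

1. Step 9 (proposed new method). Acetylene may oligomerise on nickel faster than it couples with the hindered ketone. The α-methoxyalkylnickel intermediate may undergo β-hydride elimination to ring-opened dienones, or lose the C4 configuration. Fallback by known chemistry, from 13 back to 20: oxidative cleavage of the α-hydroxy ketone 13 (either epimer) with Pb(OAc)4 in MeOH/benzene should give the methyl ester aldehyde F1. Addition of (Z)-Bu3SnCH=CHLi (from (Z)-1,2-bis(tributylstannyl)ethene and n-BuLi, THF, −78 °C), followed by trapping of the alkoxide with MeI, should give the (Z)-stannyl allylic methyl ether F2. The addition is not expected to be selective at the new methoxy carbon, so the (4R) epimer would have to be separated. Tin–lithium exchange on F2 (n-BuLi, THF, −78 °C) and intramolecular acylation of the cis-vinyllithium by the ester should close the cyclohexenone and rejoin the route at 20.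

2. Step 5. The basic ylide may enolise and conjugate the β,γ-unsaturated ketone instead of adding. Facial selectivity of the addition may be modest, and the ring expansion may pass through a free cation and lose stereochemical fidelity. Fallback, from 8 back to 11: the less basic organocerium reagent from 1-lithiocyclopropyl phenyl sulfide and CeCl3 (THF, −78 °C) should add to 8 with the same facial preference to give the tertiary carbinol F3. Acid-induced ring expansion of F3 (aq. HBF4, Et2O, 0 °C), driven by the sulfur-stabilised cyclobutyl cation and hydrolysis, should then give cyclobutanone 11.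

3. Step 8. Protonation of the enolate may show poor facial selectivity, giving back mainly the starting epimer. Fallback, from 13 back to 16: Mitsunobu inversion of the hydroxy ketone 13 with 4-nitrobenzoic acid (PPh3, DIAD, THF) should give the inverted 4-nitrobenzoate F4. Methanolysis of F4 (K2CO3, MeOH, 0 °C) should give the cis-hydroxy ketone F5, and methylation of F5 under the conditions of step 7 should give 16 directly, bypassing steps 7 and 8.

Further compounds
F1 | step 9 | methyl (2R)-2-[(1R,2S)-1-[(tert-butyldimethylsilyl)oxy]-1-(3,4,5-trimethoxyphenyl)propan-2-yl]-4-oxo-2-(prop-2-en-1-yl)butanoate | C=CC[C@](C(=O)OC)([C@H](C)[C@@H](O[Si](C)(C)C(C)(C)C)c1cc(OC)c(OC)c(OC)c1)CC=O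
F2 | step 9 | methyl (2R,4R,5Z)-2-[(1R,2S)-1-[(tert-butyldimethylsilyl)oxy]-1-(3,4,5-trimethoxyphenyl)propan-2-yl]-4-methoxy-2-(prop-2-en-1-yl)-6-(tributylstannyl)hex-5-enoate | C=CC[C@](C(=O)OC)([C@H](C)[C@@H](O[Si](C)(C)C(C)(C)C)c1cc(OC)c(OC)c(OC)c1)C[C@@H](OC)/C=C\[Sn](CCCC)(CCCC)CCCC
F3 | step 5 | (1R,2R,3S)-1-[(tert-butyldimethylsilyl)oxy]-2-methyl-3-[1-(phenylsulfanyl)cyclopropyl]-1-(3,4,5-trimethoxyphenyl)hex-5-en-3-ol | C=CC[C@@](O)(C1(Sc2ccccc2)CC1)[C@H](C)[C@@H](O[Si](C)(C)C(C)(C)C)c1cc(OC)c(OC)c(OC)c1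
F4 | step 8 | (1R,3R)-3-allyl-3-[(1R,2S)-1-[(tert-butyldimethylsilyl)oxy]-1-(3,4,5-trimethoxyphenyl)propan-2-yl]-2-oxocyclobutyl 4-nitrobenzoate | C=CC[C@]1([C@H](C)[C@@H](O[Si](C)(C)C(C)(C)C)c2cc(OC)c(OC)c(OC)c2)C[C@@H](OC(=O)c2ccc(cc2)[N+](=O)[O-])C1=O
F5 | step 8 | (2R,4R)-4-allyl-2-hydroxy-4-[(1R,2S)-1-[(tert-butyldimethylsilyl)oxy]-1-(3,4,5-trimethoxyphenyl)propan-2-yl]cyclobutan-1-one | C=CC[C@]1([C@H](C)[C@@H](O[Si](C)(C)C(C)(C)C)c2cc(OC)c(OC)c(OC)c2)C[C@@H](O)C1=O
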